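**Retrosynthetic overview**

- The strategy rests on the C2–C3–C4–C5 chain of the oxolane ring: C3 and C4 are neighbouring CH(CH3) carbons flanked by the two benzylic C–O carbons C2 and C5. Each is the one-carbon unit that a 1-lithioethyl carbenoid inserts into a C–B bond.
- The target 22 comes from its O-benzyl ether 21, and 21 from the open-chain hydroxy methyl ether 19 by closure of the O1–C2 bond with loss of methanol. The oxolane is the only ring and is formed last; C2 and C5 are set there under thermodynamic control.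
- 19 comes from the secondary boronate 11 by forming C4–C5 with the lithiated syringyl carbamate 16, followed by C–B oxidation.
- 11 comes from the α-methoxybenzyl boronate 5 by two successive insertions of the (S)-carbenoid 7, forming C2–C3 and then C3–C4.
- 5 comes from aryl boronate 1, 7 is made in the flask from ethyl benzoate 6 with sBuLi and (−)-sparteine, and carbamate 15 comes from syringaldehyde 12.

Key step: step 3

Assumption: the oxolane is numbered O1, C2 (3,4-dimethoxyphenyl-bearing), C3, C4, C5 (syringyl-bearing), so the target is (2S,3S,4R,5R), with both aryl groups on one face and both methyl groups on the other. Ethyl 2,4,6-triisopropylbenzoate and (−)-sparteine are taken as purchasable. C2 and C5 are carried as epimer mixtures until step 8.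

**Route**

Step 1
Reactants: 1 2-(3,4-dimethoxyphenyl)-4,4,5,5-tetramethyl-1,3,2-dioxaborolane
Product: 3 2-[chloro(3,4-dimethoxyphenyl)methyl]-4,4,5,5-tetramethyl-1,3,2-dioxaborolane (racemic; used crude), via dichloromethyl boronate complex 2 (not isolated)
Conditions: CH2Cl2, nBuLi, THF, −100 °C; then 1; ZnCl2, −100 °C → rt
Reagents that add atoms: dichloromethane, ClCCl
Why: Matteson homologation, in which LiCHCl2 adds to boron and the electron-rich aryl group migrates from boron to carbon with loss of chloride; the new centre (later C2) is racemic, which is acceptable because C2 is set in step 8.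

Step 2
Reactants: 3 2-[chloro(3,4-dimethoxyphenyl)methyl]-4,4,5,5-tetramethyl-1,3,2-dioxaborolane
Product: 5 2-[(3,4-dimethoxyphenyl)(methoxy)methyl]-4,4,5,5-tetramethyl-1,3,2-dioxaborolane (racemic), via methoxy boronate complex 4 (not isolated)
Conditions: NaOMe, THF/MeOH, 0 °C → rt
Reagents that add atoms: sodium methoxide, [Na+].[O-]C
Why: Matteson-type substitution of an α-chloro boronic ester, in which methoxide adds to boron and shifts from boron to carbon with displacement of chloride; direct solvolysis of the activated benzylic chloride would give the same ether.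

Step 3
Reactants: 5 2-[(3,4-dimethoxyphenyl)(methoxy)methyl]-4,4,5,5-tetramethyl-1,3,2-dioxaborolane; 6 ethyl 2,4,6-triisopropylbenzoate (two charges)
Product: 11 2-[(2R,3S)-4-(3,4-dimethoxyphenyl)-4-methoxy-3-methylbutan-2-yl]-4,4,5,5-tetramethyl-1,3,2-dioxaborolane (butyl C4 = ring C2 unspecified), via lithio benzoate 7 (not isolated), via first boronate complex 8 (not isolated), via monohomologated boronate 9 (not isolated), via second boronate complex 10 (not isolated)
Conditions: 6 (1.3 equiv), sBuLi, (−)-sparteine, Et2O, −78 °C; then 5, −78 °C → 35 °C; short silica plug, solvent swap; second charge of 6/sBuLi/(−)-sparteine, Et2O, −78 °C; then crude 9, −78 °C → 35 °C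
Reagents that add atoms: none
Why: sBuLi/(−)-sparteine removes the pro-S α-hydrogen of 6 (Hoppe-type enantioselective deprotonation) to give the configurationally stable (S)-carbenoid 7, which adds to the boron of 5 (then of 9) with retention to give boronate complexes 8 and 10. On warming, each complex undergoes a stereospecific 1,2-metallate shift in which the carbon group on boron migrates antiperiplanar to the departing triisopropylbenzoate, so the carbenoid carbon is inverted and the migrating carbon keeps its configuration; this forms C2–C3 and then C3–C4. The closest known reaction type is the iterative, reagent-controlled lithiation–borylation of pinacol boronic esters with enantioenriched 1-lithioethyl triisopropylbenzoate (assembly-line synthesis), with Matteson homologation of α-alkoxy boronic esters as the precedent for the oxygenated migrating group. No ring is closed, and C3 and C4 are each set by the (S) configuration of 7 alone, independently of the unspecified C2, so using the same enantiomer twice gives the unlike dimethyl pair (3S,4R in ring numbering) that is cis in the oxolane. Because the unlike pair requires two correct insertions, the small share of (R)-carbenoid should end up almost wholly in like-dimethyl diastereomers, which are removed by chromatography after step 8, so the enantiomeric purity of the wanted pair should exceed that of a single insertion. The step needs migration to outrun loss of the β-methoxy group from complex 10, which the far better leaving ability of the hindered carboxylate over methoxide in the absence of any Lewis acid should secure, and it needs one insertion per cycle, which is secured because the complexes persist at −78 °C while surplus 7 decomposes on warming before migration begins.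

Step 4
Reactants: 12 syringaldehyde (4-hydroxy-3,5-dimethoxybenzaldehyde)
Product: 13 4-(benzyloxy)-3,5-dimethoxybenzaldehyde
Conditions: BnBr, K2CO3, DMF, 60 °C
Reagents that add atoms: benzyl bromide, BrCc1ccccc1
Why: Williamson etherification of the phenoxide masks the acidic phenol before the organolithium chemistry.

Step 5
Reactants: 13 4-(benzyloxy)-3,5-dimethoxybenzaldehyde
Product: 14 [4-(benzyloxy)-3,5-dimethoxyphenyl]methanol
Conditions: NaBH4, MeOH, 0 °C
Reagents that add atoms: none
Why: borohydride reduction of an aryl aldehyde to the benzylic alcohol, which leaves the aryl ethers untouched.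

Step 6
Reactants: 14 [4-(benzyloxy)-3,5-dimethoxyphenyl]methanol
Product: 15 4-(benzyloxy)-3,5-dimethoxybenzyl N,N-diisopropylcarbamate
Conditions: NaH, THF, 0 °C; then iPr2NCOCl, 0 °C → reflux
Reagents that add atoms: N,N-diisopropylcarbamoyl chloride, CC(C)N(C(C)C)C(Cl)=O
Why: O-carbamoylation of the alkoxide installs the group that both directs α-lithiation and later serves as the leaving group.

Step 7
Reactants: 11 2-[(2R,3S)-4-(3,4-dimethoxyphenyl)-4-methoxy-3-methylbutan-2-yl]-4,4,5,5-tetramethyl-1,3,2-dioxaborolane; 15 4-(benzyloxy)-3,5-dimethoxybenzyl N,N-diisopropylcarbamate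
Product: 19 (2R,3S)-1-[4-(benzyloxy)-3,5-dimethoxyphenyl]-4-(3,4-dimethoxyphenyl)-4-methoxy-2,3-dimethylbutan-1-ol (C1 = ring C5 and C4 = ring C2 unspecified), via lithiated carbamate 16 (not isolated), via third boronate complex 17 (not isolated), via benzylic boronate 18 (not isolated)
Conditions: 15 (1.5 equiv), sBuLi, TMEDA, Et2O, −78 °C; then 11, −78 °C → rt; then NaOH, H2O2, THF/H2O, 0 °C → rt
Reagents that add atoms: hydrogen peroxide, OO
Why: lithiation–borylation with a carbamate-directed benzylic lithiation, in which the boronate complex rearranges by a 1,2-shift of C4 (retention at C4) with loss of the carbamate to form C4–C5, followed by stereoretentive C–B oxidation; C5 is formed without control and converges in step 8.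

Step 8
Reactants: 19 (2R,3S)-1-[4-(benzyloxy)-3,5-dimethoxyphenyl]-4-(3,4-dimethoxyphenyl)-4-methoxy-2,3-dimethylbutan-1-ol
Product: 21 (2S,3S,4R,5R)-5-[4-(benzyloxy)-3,5-dimethoxyphenyl]-2-(3,4-dimethoxyphenyl)-3,4-dimethyloxolane, via epimeric oxolane mixture 20 (not isolated)
Conditions: BF3·OEt2, CH2Cl2, −20 °C → rt, held until the epimers converge
Reagents that add atoms: none
Why: acid-mediated cycloetherification known for 2,5-diaryl-3,4-dimethyloxolane lignans, in which ionisation of the benzylic C2–OMe bond gives a para-methoxy-stabilised cation that the C5 hydroxyl captures (5-exo closure of O1–C2), and reversible re-ionisation of both benzylic C–O bonds should funnel the C2 and C5 epimers to the isomer with each aryl group trans to its neighbouring methyl group, i.e. (2S,5R) beside the fixed (3S,4R) pair.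

Step 9
Reactants: 21 (2S,3S,4R,5R)-5-[4-(benzyloxy)-3,5-dimethoxyphenyl]-2-(3,4-dimethoxyphenyl)-3,4-dimethyloxolane
Product: 22 4-[(2R,3R,4S,5S)-5-(3,4-dimethoxyphenyl)-3,4-dimethyloxolan-2-yl]-2,6-dimethoxyphenol (target; (2S,3S,4R,5R) in the ring numbering used here)
Conditions: H2 (1 atm), Pd/C, EtOAc, rt
Reagents that add atoms: none
Why: hydrogenolysis of the aryl benzyl ether under neutral conditions frees the phenol, and the oxolane benzylic C–O bonds should be cleaved much more slowly, so none of the four stereocentres is touched.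

**Compound list**

1 | 2-(3,4-dimethoxyphenyl)-4,4,5,5-tetramethyl-1,3,2-dioxaborolane | COc1ccc(B2OC(C)(C)C(C)(C)O2)cc1OC | starting material
2 | lithium (dichloromethyl)(3,4-dimethoxyphenyl)(pinacolato)borate | [Li+].COc1ccc([B-]2(C(Cl)Cl)OC(C)(C)C(C)(C)O2)cc1OC | intermediate
3 | 2-[chloro(3,4-dimethoxyphenyl)methyl]-4,4,5,5-tetramethyl-1,3,2-dioxaborolane (racemic) | COc1ccc(C(Cl)B2OC(C)(C)C(C)(C)O2)cc1OC | intermediate
4 | sodium [chloro(3,4-dimethoxyphenyl)methyl](methoxy)(pinacolato)borate | [Na+].COc1ccc(C(Cl)[B-]2(OC)OC(C)(C)C(C)(C)O2)cc1OC | intermediate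
5 | 2-[(3,4-dimethoxyphenyl)(methoxy)methyl]-4,4,5,5-tetramethyl-1,3,2-dioxaborolane (racemic) | COc1ccc(C(OC)B2OC(C)(C)C(C)(C)O2)cc1OC | intermediate
6 | ethyl 2,4,6-triisopropylbenzoate | CCOC(=O)c1c(C(C)C)cc(C(C)C)cc1C(C)C | starting material
7 | (S)-1-lithioethyl 2,4,6-triisopropylbenzoate | [Li][C@@H](C)OC(=O)c1c(C(C)C)cc(C(C)C)cc1C(C)C | intermediate
8 | lithium [(3,4-dimethoxyphenyl)(methoxy)methyl][(1S)-1-(2,4,6-triisopropylbenzoyloxy)ethyl](pinacolato)borate (benzylic carbon unspecified) | [Li+].COc1ccc(C(OC)[B-]2([C@@H](C)OC(=O)c3c(C(C)C)cc(C(C)C)cc3C(C)C)OC(C)(C)C(C)(C)O2)cc1OC | intermediate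
9 | 2-[(2R)-1-(3,4-dimethoxyphenyl)-1-methoxypropan-2-yl]-4,4,5,5-tetramethyl-1,3,2-dioxaborolane (C1 unspecified) | COc1ccc(C(OC)[C@@H](C)B2OC(C)(C)C(C)(C)O2)cc1OC | intermediate
10 | lithium [(2R)-1-(3,4-dimethoxyphenyl)-1-methoxypropan-2-yl][(1S)-1-(2,4,6-triisopropylbenzoyloxy)ethyl](pinacolato)borate (C1 unspecified) | [Li+].COc1ccc(C(OC)[C@@H](C)[B-]2([C@@H](C)OC(=O)c3c(C(C)C)cc(C(C)C)cc3C(C)C)OC(C)(C)C(C)(C)O2)cc1OC | intermediate
11 | 2-[(2R,3S)-4-(3,4-dimethoxyphenyl)-4-methoxy-3-methylbutan-2-yl]-4,4,5,5-tetramethyl-1,3,2-dioxaborolane (C4 of the butyl chain unspecified) | COc1ccc(C(OC)[C@@H](C)[C@@H](C)B2OC(C)(C)C(C)(C)O2)cc1OC | intermediate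
12 | syringaldehyde (4-hydroxy-3,5-dimethoxybenzaldehyde) | COc1cc(C=O)cc(OC)c1O | starting material
13 | 4-(benzyloxy)-3,5-dimethoxybenzaldehyde | COc1cc(C=O)cc(OC)c1OCc1ccccc1 | intermediate
14 | [4-(benzyloxy)-3,5-dimethoxyphenyl]methanol | COc1cc(CO)cc(OC)c1OCc1ccccc1 | intermediate
15 | 4-(benzyloxy)-3,5-dimethoxybenzyl N,N-diisopropylcarbamate | COc1cc(COC(=O)N(C(C)C)C(C)C)cc(OC)c1OCc1ccccc1 | intermediate
16 | [4-(benzyloxy)-3,5-dimethoxyphenyl](lithio)methyl N,N-diisopropylcarbamate (racemic) | [Li]C(OC(=O)N(C(C)C)C(C)C)c1cc(OC)c(OCc2ccccc2)c(OC)c1 | intermediate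
17 | lithium boronate complex of 11 with 16 (ring C3 and C4 as in 11; ring C2 and C5 unspecified) | [Li+].COc1ccc(C(OC)[C@@H](C)[C@@H](C)[B-]2(C(OC(=O)N(C(C)C)C(C)C)c3cc(OC)c(OCc4ccccc4)c(OC)c3)OC(C)(C)C(C)(C)O2)cc1OC | intermediate
18 | 2-[(2S,3S)-1-[4-(benzyloxy)-3,5-dimethoxyphenyl]-4-(3,4-dimethoxyphenyl)-4-methoxy-2,3-dimethylbutyl]-4,4,5,5-tetramethyl-1,3,2-dioxaborolane (C1 and C4 of the butyl chain unspecified; same spatial arrangement at ring C3 and C4 as in 11) | COc1ccc(C(OC)[C@@H](C)[C@@H](C)C(B2OC(C)(C)C(C)(C)O2)c2cc(OC)c(OCc3ccccc3)c(OC)c2)cc1OC | intermediate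
19 | (2R,3S)-1-[4-(benzyloxy)-3,5-dimethoxyphenyl]-4-(3,4-dimethoxyphenyl)-4-methoxy-2,3-dimethylbutan-1-ol (C1 and C4 unspecified) | COc1ccc(C(OC)[C@@H](C)[C@@H](C)C(O)c2cc(OC)c(OCc3ccccc3)c(OC)c2)cc1OC | intermediate
20 | (3S,4R)-5-[4-(benzyloxy)-3,5-dimethoxyphenyl]-2-(3,4-dimethoxyphenyl)-3,4-dimethyloxolane (C2 and C5 epimer mixture) | COc1ccc(C2OC(c3cc(OC)c(OCc4ccccc4)c(OC)c3)[C@H](C)[C@@H]2C)cc1OC | intermediate
21 | (2S,3S,4R,5R)-5-[4-(benzyloxy)-3,5-dimethoxyphenyl]-2-(3,4-dimethoxyphenyl)-3,4-dimethyloxolane | COc1ccc([C@H]2O[C@@H](c3cc(OC)c(OCc4ccccc4)c(OC)c3)[C@H](C)[C@@H]2C)cc1OC | intermediate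
22 | 4-[(2R,3R,4S,5S)-5-(3,4-dimethoxyphenyl)-3,4-dimethyloxolan-2-yl]-2,6-dimethoxyphenol | COc1ccc([C@H]2O[C@@H](c3cc(OC)c(O)c(OC)c3)[C@H](C)[C@@H]2C)cc1OC | target

**Step count**

Total: 9 steps. Longest linear sequence: 6 steps (steps 1, 2, 3, 7, 8, 9 from 1; equally steps 4, 5, 6, 7, 8, 9 from 12).

**Steps most likely to fail**

1. Step 3. In boronate complex 10 the methoxy group β to boron may be lost by elimination across C2–C3 faster than C3 migrates, or the electron-poor α-methoxybenzyl group of complex 8 may migrate so slowly that the complex reverts; the sparteine-bound carbenoid may also add sluggishly to the hindered secondary boronate 9. The fallback takes the C2 oxygen out of the homologation sequence and introduces it at the end by benzylic C–H oxidation. Setting out from 1, chloromethyllithium (BrCH2Cl, nBuLi, THF, −78 °C → rt) should give, through the chloromethyl boronate complex F1, the 3,4-dimethoxybenzyl pinacol boronate F2. Two cycles with 7 (made from 6 with sBuLi and (−)-sparteine, as in step 3) should give, through the first deoxy boronate complex F3, the (R)-monohomologated deoxy boronate F4 and, through the second deoxy boronate complex F5, the (2R,3R)-bishomologated deoxy boronate F6. Lithiation–borylation with 16 under the conditions of step 7 should lead through the deoxy carbamate boronate complex F7 to the deoxy benzylic boronate F8 and, after NaOH/H2O2, to the deoxy alcohol F9. DDQ (CH2Cl2, 0 °C) should then abstract hydride from the electron-rich veratryl CH2 (ring C2), and capture of the cation by the C5 hydroxyl rejoins the route at the epimeric oxolane mixture 20, which the BF3·OEt2 treatment of step 8 carries on to 21.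

2. Step 7. Addition of the stabilised benzylic anion 16 to the hindered secondary boronate 11 may be slow and reversible, so that complex 17 dissociates instead of rearranging; lithiation at the O-benzyl CH2 may also compete. The fallback builds C5 in two classical Matteson operations. Setting out from 11, LiCHCl2 (CH2Cl2, nBuLi, THF, −100 °C; ZnCl2, → rt) should give, through the dichloromethyl boronate complex F10, the α-chloro boronate F11. Benzylation of purchasable 4-bromo-2,6-dimethoxyphenol (BnBr, K2CO3, DMF) gives the aryl bromide F12, and Mg in THF converts it into the aryl Grignard reagent F13. Addition of F13 to F11 forms the aryl boronate complex F14, in which the aryl group shifts from boron to carbon with loss of chloride. This rejoins the route at the benzylic boronate 18, which is oxidised with NaOH/H2O2 as in step 7 to give 19.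

3. Step 8. Epimerisation at C5 may stay incomplete, because the syringyl benzylic C–O bond ionises slowly when the para-benzyloxy group is twisted out of conjugation by its two methoxy neighbours. Prolonged exposure to the Lewis acid may also allow irreversible Friedel–Crafts closure of the C2 cation onto the syringyl ring. The fallback fixes C5 by substrate control before ring closure and then closes the ring kinetically. Setting out from 19, Dess–Martin periodinane (CH2Cl2, rt) should give the aryl ketone F15. LiBH(sBu)3 (THF, −78 °C) should reduce it under Felkin–Anh control, with hydride approaching anti to the C3 chain and past the C4 hydrogen, to give the (1R,2R,3S)-alcohol F16, in which the C5 hydroxyl and the C4 methyl are anti. Brief treatment with BF3·OEt2 (CH2Cl2, −78 °C) should ionise only the C2–OMe bond; the C5 hydroxyl then closes the ring with retention at C5 and with the C2 aryl group trans to the C3 methyl, rejoining the route at 21.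

**Further compounds**

F1 | step 3 | lithium (chloromethyl)(3,4-dimethoxyphenyl)(pinacolato)borate | [Li+].COc1ccc([B-]2(CCl)OC(C)(C)C(C)(C)O2)cc1OC
F2 | step 3 | 2-(3,4-dimethoxybenzyl)-4,4,5,5-tetramethyl-1,3,2-dioxaborolane | COc1ccc(CB2OC(C)(C)C(C)(C)O2)cc1OC
F3 | step 3 | lithium (3,4-dimethoxybenzyl)[(1S)-1-(2,4,6-triisopropylbenzoyloxy)ethyl](pinacolato)borate | [Li+].COc1ccc(C[B-]2([C@@H](C)OC(=O)c3c(C(C)C)cc(C(C)C)cc3C(C)C)OC(C)(C)C(C)(C)O2)cc1OC
F4 | step 3 | 2-[(2R)-1-(3,4-dimethoxyphenyl)propan-2-yl]-4,4,5,5-tetramethyl-1,3,2-dioxaborolane | COc1ccc(C[C@@H](C)B2OC(C)(C)C(C)(C)O2)cc1OC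
F5 | step 3 | lithium [(2R)-1-(3,4-dimethoxyphenyl)propan-2-yl][(1S)-1-(2,4,6-triisopropylbenzoyloxy)ethyl](pinacolato)borate | [Li+].COc1ccc(C[C@@H](C)[B-]2([C@@H](C)OC(=O)c3c(C(C)C)cc(C(C)C)cc3C(C)C)OC(C)(C)C(C)(C)O2)cc1OC
F6 | step 3 | 2-[(2R,3R)-4-(3,4-dimethoxyphenyl)-3-methylbutan-2-yl]-4,4,5,5-tetramethyl-1,3,2-dioxaborolane | COc1ccc(C[C@@H](C)[C@@H](C)B2OC(C)(C)C(C)(C)O2)cc1OC
F7 | step 3 | lithium boronate complex of F6 with 16 (benzylic carbamate carbon unspecified) | [Li+].COc1ccc(C[C@@H](C)[C@@H](C)[B-]2(C(OC(=O)N(C(C)C)C(C)C)c3cc(OC)c(OCc4ccccc4)c(OC)c3)OC(C)(C)C(C)(C)O2)cc1OC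
F8 | step 3 | 2-[1-[4-(benzyloxy)-3,5-dimethoxyphenyl]-4-(3,4-dimethoxyphenyl)-2,3-dimethylbutyl]-4,4,5,5-tetramethyl-1,3,2-dioxaborolane (dimethyl pair as in F6; C1 unspecified) | COc1ccc(C[C@@H](C)[C@@H](C)C(B2OC(C)(C)C(C)(C)O2)c2cc(OC)c(OCc3ccccc3)c(OC)c2)cc1OC
F9 | step 3 | (2R,3R)-1-[4-(benzyloxy)-3,5-dimethoxyphenyl]-4-(3,4-dimethoxyphenyl)-2,3-dimethylbutan-1-ol (C1 unspecified) | COc1ccc(C[C@@H](C)[C@@H](C)C(O)c2cc(OC)c(OCc3ccccc3)c(OC)c2)cc1OC
F10 | step 7 | lithium (dichloromethyl)[(2R,3S)-4-(3,4-dimethoxyphenyl)-4-methoxy-3-methylbutan-2-yl](pinacolato)borate | [Li+].COc1ccc(C(OC)[C@@H](C)[C@@H](C)[B-]2(C(Cl)Cl)OC(C)(C)C(C)(C)O2)cc1OC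
F11 | step 7 | 2-[1-chloro-4-(3,4-dimethoxyphenyl)-4-methoxy-2,3-dimethylbutyl]-4,4,5,5-tetramethyl-1,3,2-dioxaborolane (dimethyl pair as in 11; C1 and C4 unspecified) | COc1ccc(C(OC)[C@@H](C)[C@@H](C)C(Cl)B2OC(C)(C)C(C)(C)O2)cc1OC
F12 | step 7 | 2-(benzyloxy)-5-bromo-1,3-dimethoxybenzene | COc1cc(Br)cc(OC)c1OCc1ccccc1
F13 | step 7 | [4-(benzyloxy)-3,5-dimethoxyphenyl]magnesium bromide | COc1cc([Mg]Br)cc(OC)c1OCc1ccccc1
F14 | step 7 | bromomagnesium [4-(benzyloxy)-3,5-dimethoxyphenyl][1-chloro-4-(3,4-dimethoxyphenyl)-4-methoxy-2,3-dimethylbutyl](pinacolato)borate | [Mg+]Br.COc1ccc(C(OC)[C@@H](C)[C@@H](C)C(Cl)[B-]2(c3cc(OC)c(OCc4ccccc4)c(OC)c3)OC(C)(C)C(C)(C)O2)cc1OC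
F15 | step 8 | (2R,3S)-1-[4-(benzyloxy)-3,5-dimethoxyphenyl]-4-(3,4-dimethoxyphenyl)-4-methoxy-2,3-dimethylbutan-1-one (C4 unspecified) | COc1ccc(C(OC)[C@@H](C)[C@@H](C)C(=O)c2cc(OC)c(OCc3ccccc3)c(OC)c2)cc1OC
F16 | step 8 | (1R,2R,3S)-1-[4-(benzyloxy)-3,5-dimethoxyphenyl]-4-(3,4-dimethoxyphenyl)-4-methoxy-2,3-dimethylbutan-1-ol (C4 unspecified) | COc1ccc(C(OC)[C@@H](C)[C@@H](C)[C@@H](O)c2cc(OC)c(OCc3ccccc3)c(OC)c2)cc1OC
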